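**Plan**

- Retrosynthesis: the C14 acid is masked as a tert-butyl ester and the C8 angelate is cut at C8–O (with inversion). The ten-membered carbocycle (ring A) is then opened at C7–C8. The precursor is taken apart at C7=C11 (metathesis), O6–C12 (ester), C6–C7 (vinyl addition), C9–C10 (alkenyl–aldehyde coupling) and C1=C10 (Wittig).
- Enabling feature: C7 of the γ-lactone (ring B: O6, C6, C7, C11, C12) carries the C8 carbinol and sits next to the exocyclic C11=C13 methylene. This is the retron of an allylmetal formed at C13 of a 3-(bromomethyl)butenolide (C13–C11=C7) adding through C7 to a C8 aldehyde.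
- Forward: nerol supplies C1–C6 and C15 with the 4Z olefin. Iodo-Wittig olefination and Nozaki–Hiyama–Kishi coupling with (R)-glyceraldehyde acetonide add C10/C14 and C9/C8. Ring B is then built on C6 (vinylation, acylation with 2-(bromomethyl)acrylic acid, ring-closing metathesis). Ring A closes last by CrCl2-mediated allylation, followed by C8 angeloylation and ester cleavage.
- Stereochemistry: C9 comes from Felkin–Anh addition to the glyceraldehyde, whose own centre is later excised. C6 comes from ligand-controlled vinylzinc addition. C7 comes from bonding anti to the C6 side chain. C8 comes from the matched chair/Felkin–Anh closure, which should give the 8R carbinol; Mitsunobu angeloylation inverts it to the required 8S.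
- Olefin geometry: 4Z from nerol; 1(10)E from the stabilised iodo ylide and stereoretentive coupling; both angelates are introduced by methods that do not isomerise the Z acyl group.

Key step: step 13

Remark: germacrane numbering is used for every intermediate (ring A = C1 to C10; C11, C12, C13 = lactone carbons; C14 = carboxyl carbon; C15 = methyl on C4), and the dioxolane carbon that becomes the aldehyde is called C8.

**Route**

Step 1
Reactants: 1 nerol
Product: 2 neryl acetate
Conditions: Ac2O, pyridine, DMAP (cat.), CH2Cl2, 0 °C → rt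
Reagents that add atoms: acetic anhydride, CC(=O)OC(C)=O
Why: Pyridine/DMAP-catalysed O-acylation of the primary allylic alcohol is routine and installs the electron-withdrawing allylic ester that deactivates the future C4=C5 olefin towards the peracid of step 2; no stereocentre is formed.

Step 2
Reactants: 2 neryl acetate
Product: 3 (±)-6,7-epoxyneryl acetate
Conditions: mCPBA, NaHCO3, CH2Cl2, 0 °C
Reagents that add atoms: 3-chloroperoxybenzoic acid (mCPBA), O=C(OO)c1cccc(Cl)c1
Why: Prilezhaev epoxidation is electrophilic and should take the remote, more electron-rich trisubstituted olefin in preference to the one deactivated by the allylic acetate; the epoxide carbon is formed racemic and is excised in step 3.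

Step 3
Reactants: 3 (±)-6,7-epoxyneryl acetate
Product: 5 (2Z)-3-methyl-6-oxohex-2-en-1-yl acetate, via vicinal diol 4 (not isolated)
Conditions: H5IO6, THF/H2O, 0 °C
Reagents that add atoms: none
Why: Periodic acid hydrolyses the epoxide to the vicinal diol 4 and cleaves it in the same flask (Malaprade glycol cleavage), releasing the C1 aldehyde and acetone without touching the Z olefin or the acetate.

Step 4
Reactants: 5 (2Z)-3-methyl-6-oxohex-2-en-1-yl acetate; 6 tert-butyl (triphenylphosphoranylidene)acetate
Product: 8 tert-butyl (2Z,6Z)-8-acetoxy-2-iodo-6-methylocta-2,6-dienoate, via iodo ylide 7 (not isolated)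
Conditions: 6, NIS, CH2Cl2, −20 °C; then 5, K2CO3, rt
Reagents that add atoms: N-iodosuccinimide, O=C1CCC(=O)N1I
Why: Wittig olefination with the ester-stabilised α-iodo ylide 7, made in the flask by iodination of 6 with NIS, should place the chain trans to the ester and so give mainly the (Z)-α-iodoenoate (C2 cis to iodine), the minor E isomer being removed by chromatography; no stereocentre is formed.

Step 5
Reactants: 8 tert-butyl (2Z,6Z)-8-acetoxy-2-iodo-6-methylocta-2,6-dienoate; 9 (R)-2,3-O-isopropylideneglyceraldehyde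
Product: 11 tert-butyl (2E,6Z)-8-acetoxy-2-{(S)-[(4R)-2,2-dimethyl-1,3-dioxolan-4-yl](hydroxy)methyl}-6-methylocta-2,6-dienoate, via alkenylchromium dichloride 10 (not isolated)
Conditions: CrCl2, NiCl2 (cat.), DMSO, rt; then H2O
Reagents that add atoms: none
Why: Nozaki–Hiyama–Kishi coupling: zerovalent nickel inserts into the C10–I bond, transmetalation gives the alkenyl trivalent chromium species 10 with retention of olefin geometry, and this adds to the aldehyde under Felkin–Anh control (attack anti to the α-C–O bond of the dioxolane) to set C9 as S in the anti adduct, the minor syn isomer being separated; the allylic acetate and the ester are inert to CrCl2.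

Step 6
Reactants: 11 the (9S)-allylic alcohol; 12 angelic acid
Product: 14 tert-butyl (2E,6Z)-8-acetoxy-2-{(S)-[(4R)-2,2-dimethyl-1,3-dioxolan-4-yl][(Z)-2-methylbut-2-enoyloxy]methyl}-6-methylocta-2,6-dienoate, via angelic 2,4,6-trichlorobenzoic anhydride 13 (not isolated)
Conditions: 12, 2,4,6-Cl3C6H2COCl, Et3N, PhMe, rt; then 11, 80 °C
Reagents that add atoms: none
Why: Mixed-anhydride (Yamaguchi-type) esterification run without a nucleophilic catalyst acylates the hindered allylic alcohol while avoiding the addition–elimination pathway that isomerises angelates to tiglates; C9 is not touched.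

Step 7
Reactants: 14 the C9 angelate with C6 acetate
Product: 15 tert-butyl (2E,6Z)-2-{(S)-[(4R)-2,2-dimethyl-1,3-dioxolan-4-yl][(Z)-2-methylbut-2-enoyloxy]methyl}-8-hydroxy-6-methylocta-2,6-dienoate
Conditions: K2CO3 (cat.), MeOH, 0 °C
Reagents that add atoms: none
Why: Base-catalysed transesterification with methanol removes the unhindered primary acetate much faster than it attacks the hindered conjugated angelate or the tert-butyl ester, and the acetonide is stable to base.

Step 8
Reactants: 15 the C6 allylic alcohol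
Product: 16 tert-butyl (2E,6Z)-2-{(S)-[(4R)-2,2-dimethyl-1,3-dioxolan-4-yl][(Z)-2-methylbut-2-enoyloxy]methyl}-6-methyl-8-oxoocta-2,6-dienoate
Conditions: MnO2, CH2Cl2, rt
Reagents that add atoms: none
Why: Heterogeneous allylic oxidation with MnO2 under neutral conditions should give the Z-enal without Z to E isomerisation or over-oxidation, and the aldehyde is used at once.

Step 9
Reactants: 16 the (4Z)-enal
Product: 17 tert-butyl (2E,6Z,8S)-2-{(S)-[(4R)-2,2-dimethyl-1,3-dioxolan-4-yl][(Z)-2-methylbut-2-enoyloxy]methyl}-8-hydroxy-6-methyldeca-2,6,9-trienoate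
Conditions: (CH2=CH)2Zn [from CH2=CHMgBr and ZnCl2, MgBrCl precipitated with 1,4-dioxane], (−)-MIB (cat.), PhMe, −30 → 0 °C; then H2O
Reagents that add atoms: divinylzinc, C=C[Zn]C=C (generated from vinylmagnesium bromide, C=C[Mg]Br)
Why: Amino-alcohol-catalysed enantioselective addition of an organozinc to an aldehyde: the zinc aminoalkoxide of (−)-MIB activates the enal and delivers a vinyl group to its Si face, setting C6 as S under catalyst control (C9 is too remote to interfere), while esters and the acetonide are inert to the organozinc.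

Step 10
Reactants: 17 the (6S)-dienol; 18 2-(bromomethyl)acrylic acid
Product: 20 tert-butyl (2E,6Z,8S)-8-{[2-(bromomethyl)prop-2-enoyl]oxy}-2-{(S)-[(4R)-2,2-dimethyl-1,3-dioxolan-4-yl][(Z)-2-methylbut-2-enoyloxy]methyl}-6-methyldeca-2,6,9-trienoate, via 2-(bromomethyl)acryloyl chloride 19 (not isolated)
Conditions: 18, (COCl)2, DMF (cat.), CH2Cl2, 0 °C → rt, concentrate; then 17, 2,6-lutidine, CH2Cl2, −20 → 0 °C
Reagents that add atoms: none
Why: O-Acylation of the bis-allylic secondary alcohol with the acid chloride 19 prepared in the same flask, with the hindered base 2,6-lutidine so that no amine or nucleophilic catalyst displaces the activated allylic bromide; C6 is retained.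

Step 11
Reactants: 20 the (6S)-2-(bromomethyl)acrylate
Product: 21 tert-butyl (2E,6Z)-7-[(2R)-4-(bromomethyl)-5-oxo-2,5-dihydrofuran-2-yl]-2-{(S)-[(4R)-2,2-dimethyl-1,3-dioxolan-4-yl][(Z)-2-methylbut-2-enoyloxy]methyl}-6-methylhepta-2,6-dienoate
Conditions: second-generation Grubbs catalyst (cat.), CH2Cl2, 40 °C, high dilution
Reagents that add atoms: none
Why: Ring-closing metathesis between the monosubstituted C7 vinyl group and the 1,1-disubstituted acrylate olefin closes the five-membered butenolide (ring B, new C7=C11) with loss of ethene, the trisubstituted olefins being too hindered and the allylic bromide inert towards the ruthenium carbene.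

Step 12
Reactants: 21 the 3-(bromomethyl)butenolide acetonide
Product: 23 tert-butyl (2E,6Z)-7-[(2R)-4-(bromomethyl)-5-oxo-2,5-dihydrofuran-2-yl]-6-methyl-2-{(1S)-1-[(Z)-2-methylbut-2-enoyloxy]-2-oxoethyl}hepta-2,6-dienoate, via terminal 1,2-diol 22 (not isolated)
Conditions: H5IO6, EtOAc, rt
Reagents that add atoms: none
Why: Periodic acid in ethyl acetate hydrolyses the terminal acetonide and cleaves the released 1,2-diol 22 in one operation (glycol cleavage), turning the auxiliary glyceraldehyde stereocentre into the C8 aldehyde carbon (its CH2O neighbour leaves as formaldehyde) under non-basic conditions that should not epimerise C9 or C6; the aldehyde is used crude.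

Step 13
Reactants: 23 the (6R,9S)-3-(bromomethyl)butenolide aldehyde
Product: 25 tert-butyl (1(10)E,4Z,6R,7R,8R,9S)-9-angeloyloxy-8-hydroxygermacra-1(10),4,11(13)-trien-12,6-olid-14-oate, via allylchromium dichloride 24 (not isolated)
Conditions: CrCl2 (excess), THF, rt, slow addition of 23 (high dilution); then H2O
Reagents that add atoms: none
Why: CrCl2 (two equivalents per bromide) reduces the activated allylic C13–Br bond of 23 to the allylic trivalent chromium species 24, which adds to the tethered C8 aldehyde through its γ-carbon C7 in a closed six-membered chair, forming C7–C8, shifting the double bond to C11=C13 and closing ring A. The closest known chemistry is the divalent-chromium Barbier (Nozaki–Hiyama) allylation of aldehydes with 3-(bromomethyl)furan-2(5H)-ones and the chromium-mediated macrocyclic allylation of ω-formyl allylic bromides; ring A closes as a 10-exo-trig addition to the aldehyde carbonyl, helped by the two ring-cis olefins (C4=C5 and C1=C10) that bend the chain ends towards each other. C7 is controlled by C6: the C5 side chain shields one face of the planar butenolide, so C8 bonds anti to it and the lactone becomes trans-fused. C8 is controlled by the chair, in which the butenolide (C6 trans to C13) and the aldehyde substituent C9 are both equatorial, and by the C9 angelate, whose Felkin–Anh preference (C7 approaching anti to the C9–O bond) selects the same aldehyde face; both elements, and the gauche C6–C7–C8–C9 torsion of the forming ring, point to the 8R carbinol (hydroxyl on the same ring face as H7), the C8 epimer of the natural configuration that step 14 is designed to invert. The selectivities needed are γ- over α-attack, secured by the cyclic transition state of allylchromium reagents, and ring closure over protonation or dimerisation, secured by slow addition into excess CrCl2 at high dilution. Because ring B is already closed on O6 the new C8 alkoxide cannot compete for C12, and the bulky tert-butyl ester keeps it from lactonising onto C14.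

Step 14
Reactants: 25 the (8R)-alcohol; 12 angelic acid
Product: 27 tert-butyl (1(10)E,4Z,6R,7S,8S,9S)-8,9-bis(angeloyloxy)germacra-1(10),4,11(13)-trien-12,6-olid-14-oate, via C8 alkoxyphosphonium angelate 26 (not isolated)
Conditions: 12, PPh3, DIAD (premixed), PhMe, 0 °C → rt
Reagents that add atoms: none
Why: Mitsunobu esterification: the C8 hydroxyl is activated as the alkoxyphosphonium 26 and displaced by angelate in an SN2 reaction with inversion, turning 8R into the required 8S, and because the acid reacts as a carboxylate and is never activated at its carbonyl the Z geometry of the angeloyl group is retained.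

Step 15
Reactants: 27 the tert-butyl ester of the target
Product: 28 (1(10)E,4Z,6R,7S,8S,9S)-8,9-bis(angeloyloxy)germacra-1(10),4,11(13)-trien-12,6-olid-14-oic acid (CNP0154468.1)
Conditions: CF3CO2H, CH2Cl2, 0 °C
Reagents that add atoms: none
Why: Acidolysis of the tert-butyl ester (alkyl–oxygen cleavage with loss of 2-methylpropene) frees the C14 acid under conditions that the α-methylene lactone, the angelates and the electron-poor C1=C10 olefin should tolerate at 0 °C; no stereocentre is affected.

**Compound list**

1 | nerol, (2Z)-3,7-dimethylocta-2,6-dien-1-ol | CC(C)=CCC/C(C)=C\CO | starting material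
2 | neryl acetate, (2Z)-3,7-dimethylocta-2,6-dien-1-yl acetate | CC(C)=CCC/C(C)=C\COC(C)=O | intermediate
3 | (±)-6,7-epoxyneryl acetate, (2Z)-5-(3,3-dimethyloxiran-2-yl)-3-methylpent-2-en-1-yl acetate, racemic at the oxirane carbon | CC1(C)OC1CC/C(C)=C\COC(C)=O | intermediate
4 | (±)-(2Z)-6,7-dihydroxy-3,7-dimethyloct-2-en-1-yl acetate (not isolated) | CC(C)(O)C(O)CC/C(C)=C\COC(C)=O | intermediate
5 | (2Z)-3-methyl-6-oxohex-2-en-1-yl acetate (C1 aldehyde) | O=CCC/C(C)=C\COC(C)=O | intermediate
6 | tert-butyl (triphenylphosphoranylidene)acetate | CC(C)(C)OC(=O)C=P(c1ccccc1)(c1ccccc1)c1ccccc1 | starting material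
7 | tert-butyl iodo(triphenylphosphoranylidene)acetate (not isolated) | CC(C)(C)OC(=O)C(I)=P(c1ccccc1)(c1ccccc1)c1ccccc1 | intermediate
8 | tert-butyl (2Z,6Z)-8-acetoxy-2-iodo-6-methylocta-2,6-dienoate | CC(=O)OC/C=C(/C)CC/C=C(/C(=O)OC(C)(C)C)I | intermediate
9 | (R)-2,3-O-isopropylideneglyceraldehyde | CC1(C)OC[C@H](C=O)O1 | starting material
10 | [(1Z,5Z)-7-acetoxy-1-(tert-butoxycarbonyl)-5-methylhepta-1,5-dien-1-yl]chromium dichloride (not isolated) | CC(=O)OC/C=C(/C)CC/C=C(/C(=O)OC(C)(C)C)[Cr](Cl)Cl | intermediate
11 | tert-butyl (2E,6Z)-8-acetoxy-2-{(S)-[(4R)-2,2-dimethyl-1,3-dioxolan-4-yl](hydroxy)methyl}-6-methylocta-2,6-dienoate (9S, anti adduct) | CC(=O)OC/C=C(/C)CC/C=C(/C(=O)OC(C)(C)C)[C@H](O)[C@H]1COC(C)(C)O1 | intermediate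
12 | angelic acid, (Z)-2-methylbut-2-enoic acid | C/C=C(/C)C(=O)O | starting material
13 | (Z)-2-methylbut-2-enoic 2,4,6-trichlorobenzoic anhydride (not isolated) | C/C=C(/C)C(=O)OC(=O)c1c(Cl)cc(Cl)cc1Cl | intermediate
14 | tert-butyl (2E,6Z)-8-acetoxy-2-{(S)-[(4R)-2,2-dimethyl-1,3-dioxolan-4-yl][(Z)-2-methylbut-2-enoyloxy]methyl}-6-methylocta-2,6-dienoate | CC(=O)OC/C=C(/C)CC/C=C(/C(=O)OC(C)(C)C)[C@H](OC(=O)/C(C)=C\C)[C@H]1COC(C)(C)O1 | intermediate
15 | tert-butyl (2E,6Z)-2-{(S)-[(4R)-2,2-dimethyl-1,3-dioxolan-4-yl][(Z)-2-methylbut-2-enoyloxy]methyl}-8-hydroxy-6-methylocta-2,6-dienoate | OC/C=C(/C)CC/C=C(/C(=O)OC(C)(C)C)[C@H](OC(=O)/C(C)=C\C)[C@H]1COC(C)(C)O1 | intermediate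
16 | tert-butyl (2E,6Z)-2-{(S)-[(4R)-2,2-dimethyl-1,3-dioxolan-4-yl][(Z)-2-methylbut-2-enoyloxy]methyl}-6-methyl-8-oxoocta-2,6-dienoate | O=C/C=C(/C)CC/C=C(/C(=O)OC(C)(C)C)[C@H](OC(=O)/C(C)=C\C)[C@H]1COC(C)(C)O1 | intermediate
17 | tert-butyl (2E,6Z,8S)-2-{(S)-[(4R)-2,2-dimethyl-1,3-dioxolan-4-yl][(Z)-2-methylbut-2-enoyloxy]methyl}-8-hydroxy-6-methyldeca-2,6,9-trienoate (6S carbinol) | C=C[C@H](O)/C=C(/C)CC/C=C(/C(=O)OC(C)(C)C)[C@H](OC(=O)/C(C)=C\C)[C@H]1COC(C)(C)O1 | intermediate
18 | 2-(bromomethyl)acrylic acid | C=C(CBr)C(=O)O | starting material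
19 | 2-(bromomethyl)acryloyl chloride (not isolated) | C=C(CBr)C(=O)Cl | intermediate
20 | tert-butyl (2E,6Z,8S)-8-{[2-(bromomethyl)prop-2-enoyl]oxy}-2-{(S)-[(4R)-2,2-dimethyl-1,3-dioxolan-4-yl][(Z)-2-methylbut-2-enoyloxy]methyl}-6-methyldeca-2,6,9-trienoate | C=C(CBr)C(=O)O[C@@H](C=C)/C=C(/C)CC/C=C(/C(=O)OC(C)(C)C)[C@H](OC(=O)/C(C)=C\C)[C@H]1COC(C)(C)O1 | intermediate
21 | tert-butyl (2E,6Z)-7-[(2R)-4-(bromomethyl)-5-oxo-2,5-dihydrofuran-2-yl]-2-{(S)-[(4R)-2,2-dimethyl-1,3-dioxolan-4-yl][(Z)-2-methylbut-2-enoyloxy]methyl}-6-methylhepta-2,6-dienoate | O=C1O[C@H](/C=C(/C)CC/C=C(/C(=O)OC(C)(C)C)[C@H](OC(=O)/C(C)=C\C)[C@H]2COC(C)(C)O2)C=C1CBr | intermediate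
22 | tert-butyl (2E,6Z)-7-[(2R)-4-(bromomethyl)-5-oxo-2,5-dihydrofuran-2-yl]-2-{(1S,2R)-2,3-dihydroxy-1-[(Z)-2-methylbut-2-enoyloxy]propyl}-6-methylhepta-2,6-dienoate (not isolated) | O=C1O[C@H](/C=C(/C)CC/C=C(/C(=O)OC(C)(C)C)[C@H](OC(=O)/C(C)=C\C)[C@H](O)CO)C=C1CBr | intermediate
23 | tert-butyl (2E,6Z)-7-[(2R)-4-(bromomethyl)-5-oxo-2,5-dihydrofuran-2-yl]-6-methyl-2-{(1S)-1-[(Z)-2-methylbut-2-enoyloxy]-2-oxoethyl}hepta-2,6-dienoate (6R,9S; precursor of the key step) | O=C1O[C@H](/C=C(/C)CC/C=C(/C(=O)OC(C)(C)C)[C@H](OC(=O)/C(C)=C\C)C=O)C=C1CBr | intermediate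
24 | C13 dichlorochromium analogue of 23 (allylchromium dichloride, not isolated) | O=C1O[C@H](/C=C(/C)CC/C=C(/C(=O)OC(C)(C)C)[C@H](OC(=O)/C(C)=C\C)C=O)C=C1C[Cr](Cl)Cl | intermediate
25 | tert-butyl (1(10)E,4Z,6R,7R,8R,9S)-9-angeloyloxy-8-hydroxygermacra-1(10),4,11(13)-trien-12,6-olid-14-oate; trans-fused lactone, C8 hydroxyl on the ring face of H7 (C7 is spatially as in 28; its descriptor is R only because the free hydroxyl changes the CIP ranking) | C=C1C(=O)O[C@@H]2/C=C(/C)CC/C=C(/C(=O)OC(C)(C)C)[C@H](OC(=O)/C(C)=C\C)[C@H](O)[C@@H]12 | intermediate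
26 | C8 O-triphenylphosphonium derivative of 25 with angelate counter-ion (not isolated) | C=C1C(=O)O[C@@H]2/C=C(/C)CC/C=C(/C(=O)OC(C)(C)C)[C@H](OC(=O)/C(C)=C\C)[C@H](O[P+](c3ccccc3)(c3ccccc3)c3ccccc3)[C@@H]12.C/C=C(/C)C(=O)[O-] | intermediate
27 | tert-butyl (1(10)E,4Z,6R,7S,8S,9S)-8,9-bis(angeloyloxy)germacra-1(10),4,11(13)-trien-12,6-olid-14-oate | C=C1C(=O)O[C@@H]2/C=C(/C)CC/C=C(/C(=O)OC(C)(C)C)[C@H](OC(=O)/C(C)=C\C)[C@@H](OC(=O)/C(C)=C\C)[C@@H]12 | intermediate
28 | (1(10)E,4Z,6R,7S,8S,9S)-8,9-bis(angeloyloxy)germacra-1(10),4,11(13)-trien-12,6-olid-14-oic acid (CNP0154468.1) | C=C1C(=O)O[C@@H]2/C=C(/C)CC/C=C(/C(=O)O)[C@H](OC(=O)/C(C)=C\C)[C@@H](OC(=O)/C(C)=C\C)[C@@H]12 | target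

**Totals**

Total step count: 15.
Longest linear sequence: 15 steps (1 to 28); the building blocks 6, 9, 12 and 18 are commercial and enter directly.

**Steps most likely to fail**

1. Step 13. The allylic chromium species may be protonated or couple intermolecularly before the strained ten-membered ring closes, or the α-acyloxy aldehyde may be reduced or epimerised under the reducing, Lewis acidic conditions. The fallback sets out from 23 and returns at 25. Pd2(dba)3-catalysed borylation of the C13 bromide with bis(pinacolato)diboron in toluene gives the pinacol allylboronate aldehyde F1, a stable, non-basic allyl donor. At high dilution on warming (Sc(OTf)3 as catalyst if needed) it should undergo intramolecular allylboration through the same closed chair to the C8 O-pinacolboronate F2. Mild aqueous hydrolysis then gives 25 with the same configuration.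

2. Step 14. Elimination of the activated C8 oxygen (towards C7 or C9) or participation of the neighbouring C9 angelate carbonyl may divert the displacement and erode the inversion. The fallback sets out from 25 and returns at 27. Oxidation with Dess–Martin periodinane (NaHCO3 buffer) gives the C8 ketone F3, which is reduced at once at −78 °C with LiAlH(OtBu)3. Hydride should add anti to the C9–O bond (Felkin–Anh) to give the 8S alcohol F4. Esterification of F4 with 12 under the mixed-anhydride conditions of step 6 (retention) then gives 27.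

3. Step 9. Insufficient facial control by the zinc aminoalkoxide on the polyfunctional substrate, uncatalysed background addition, or Z to E drift of the enal would leave C6 epimers that are hard to separate. The fallback sets out from 16 and returns at 17. Me2Zn/ProPhenol-mediated enantioselective addition of trimethylsilylacetylene (ligand enantiomer chosen for Si-face attack) gives the trimethylsilyl propargylic alcohol F5 (6R by CIP, same spatial sense as 17). K2CO3 in MeOH removes the silyl group to give the terminal propargylic alcohol F6. Semihydrogenation over Pd/CaCO3 poisoned with Pb(OAc)2, with quinoline, gives 17.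

**Further compounds**

F1 | step 13 | pinacol allylboronate aldehyde (C13 pinacolboryl analogue of 23) | O=C1O[C@H](/C=C(/C)CC/C=C(/C(=O)OC(C)(C)C)[C@H](OC(=O)/C(C)=C\C)C=O)C=C1CB2OC(C)(C)C(C)(C)O2
F2 | step 13 | C8 O-pinacolboronate of 25 | C=C1C(=O)O[C@@H]2/C=C(/C)CC/C=C(/C(=O)OC(C)(C)C)[C@H](OC(=O)/C(C)=C\C)[C@H](OB3OC(C)(C)C(C)(C)O3)[C@@H]12
F3 | step 14 | C8 ketone, tert-butyl (6R,7S,9S)-9-angeloyloxy-8-oxogermacra-1(10),4,11(13)-trien-12,6-olid-14-oate | C=C1C(=O)O[C@@H]2/C=C(/C)CC/C=C(/C(=O)OC(C)(C)C)[C@H](OC(=O)/C(C)=C\C)C(=O)[C@@H]12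
F4 | step 14 | 8S alcohol (C8 epimer of 25) | C=C1C(=O)O[C@@H]2/C=C(/C)CC/C=C(/C(=O)OC(C)(C)C)[C@H](OC(=O)/C(C)=C\C)[C@@H](O)[C@@H]12
F5 | step 9 | trimethylsilyl propargylic alcohol (6R; C7 alkyne analogue of 17 bearing SiMe3) | C[Si](C)(C)C#C[C@H](O)/C=C(/C)CC/C=C(/C(=O)OC(C)(C)C)[C@H](OC(=O)/C(C)=C\C)[C@H]1COC(C)(C)O1
F6 | step 9 | terminal propargylic alcohol (6R) | C#C[C@H](O)/C=C(/C)CC/C=C(/C(=O)OC(C)(C)C)[C@H](OC(=O)/C(C)=C\C)[C@H]1COC(C)(C)O1
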